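The ring B quinone is traced back to a dibenzyl hydroquinone and the C2 methylene to a mixed acetal; the pyran ring is then cut at O1–C2 and C3–C4.
The pyran ring (O1, C2, C3, C4, C4a, C8a) is the formal [4+2] adduct of the ring A ortho-quinone methide O1=C8a–C4a=C4 and an enol ether C2=C3 that carries ring B on C3.
Forward, ring A is built up to an O-Boc salicyl alcohol. A ring B iodide is joined by Negishi coupling to a two-carbon unit from trichloroethylene already bound to the auxiliary oxygen, and cis-semihydrogenation gives the (Z)-enol ether.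
The cycloaddition of the two fragments closes the only ring that has to be made; acetal reduction, hydrogenolysis and hydroquinone oxidation finish the target.
C3 (S), the only stereocentre, is set in the cycloaddition by the (1R,2S)-2-phenylcyclohexyl group on the enol ether oxygen; the temporary centre C2 is erased afterwards.

Key step: step 13

Assumption: the (Z)-enol ether is taken to react through its s-trans C=C–O–C conformer with the carbinol C–H in the alkene plane. On this model the (1R,2S) auxiliary leads to (2S,3S); if experiment shows the opposite sense, the equally available (1S,2R) alcohol is used with no other change.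

Step 1
Reactants: 1 2-hydroxy-3,4-dimethoxybenzaldehyde
Product: 2 2-(benzyloxy)-3,4-dimethoxybenzaldehyde
Conditions: BnBr, K2CO3, DMF, rt → 50 °C
Reagents that add atoms: benzyl bromide, BrCc1ccccc1
Why: Williamson etherification of the only acidic site masks the future C8 hydroxyl with a group that stays on until the final hydrogenolysis.

Step 2
Reactants: 2 2-(benzyloxy)-3,4-dimethoxybenzaldehyde
Product: 4 2-(benzyloxy)-3,4-dimethoxyphenol, via aryl formate 3 (not isolated)
Conditions: 30% H2O2, H2SO4 (cat.), MeOH, rt
Reagents that add atoms: hydrogen peroxide, OO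
Why: In this acid-catalysed Dakin oxidation the electron-rich aryl group migrates to oxygen and formate 3 is methanolysed in the same pot, which installs the oxygen that becomes O1.

Step 3
Reactants: 4 2-(benzyloxy)-3,4-dimethoxyphenol
Product: 5 3-(benzyloxy)-2-hydroxy-4,5-dimethoxybenzaldehyde
Conditions: MgCl2, Et3N, (CH2O)n, MeCN, reflux; aq. HCl work-up
Reagents that add atoms: paraformaldehyde (as formaldehyde), C=O
Why: In the Casnati–Skattebøl ortho-formylation the magnesium phenoxide delivers formaldehyde to the only free ortho position and a second formaldehyde accepts hydride, which places the future C4 next to the O1 oxygen.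

Step 4
Reactants: 5 3-(benzyloxy)-2-hydroxy-4,5-dimethoxybenzaldehyde
Product: 6 tert-butyl 2-(benzyloxy)-6-formyl-3,4-dimethoxyphenyl carbonate
Conditions: Boc2O, i-Pr2NEt, DMAP (cat.), CH2Cl2, rt
Reagents that add atoms: di-tert-butyl dicarbonate, CC(C)(C)OC(=O)OC(=O)OC(C)(C)C
Why: DMAP-catalysed O-acylation of the phenol installs the carbonate that later acts as the migrating and leaving group, and the aldehyde is inert to these conditions.

Step 5
Reactants: 6 tert-butyl 2-(benzyloxy)-6-formyl-3,4-dimethoxyphenyl carbonate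
Product: 7 tert-butyl 2-(benzyloxy)-6-(hydroxymethyl)-3,4-dimethoxyphenyl carbonate
Conditions: BH3·THF, THF, −10 → 0 °C; pH 7 buffer
Reagents that add atoms: none
Why: Chemoselective borane reduction proceeds through a weakly nucleophilic borate ester that should not pull the Boc group across, so the quinone methide is not released early as it would be from a borohydride-derived alkoxide.

Step 6
Reactants: 8 2,3-dimethoxyphenol
Product: 9 2,3-dimethoxy-1,4-benzoquinone
Conditions: (KSO3)2NO (2.2 equiv), KH2PO4, H2O/acetone, rt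
Reagents that add atoms: potassium nitrosodisulfonate, [K+].[K+].[O]N(S(=O)(=O)[O-])S(=O)(=O)[O-]
Why: In the Teuber oxidation one nitrosodisulfonate radical removes the phenolic hydrogen and a second delivers oxygen to the free para position, which fixes the 1,4-dioxygen pattern of ring B.

Step 7
Reactants: 9 2,3-dimethoxy-1,4-benzoquinone
Product: 10 2,3-dimethoxybenzene-1,4-diol
Conditions: Na2S2O4, EtOAc/H2O, rt, Ar
Reagents that add atoms: none
Why: Dithionite reduction of a para-quinone is a fast two-electron transfer that leaves the methyl ethers alone.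

Step 8
Reactants: 10 2,3-dimethoxybenzene-1,4-diol
Product: 11 1,4-bis(benzyloxy)-2,3-dimethoxybenzene
Conditions: BnBr (2.4 equiv), K2CO3, DMF, 50 °C, Ar
Reagents that add atoms: benzyl bromide, BrCc1ccccc1
Why: Double Williamson etherification under inert gas stores the quinone as a symmetrical hydroquinone diether that tolerates organometallic, Lewis acidic and hydride reagents.

Step 9
Reactants: 11 1,4-bis(benzyloxy)-2,3-dimethoxybenzene
Product: 12 1,4-bis(benzyloxy)-5-iodo-2,3-dimethoxybenzene
Conditions: NIS (1.0 equiv), CF3CO2H (cat.), MeCN, rt, dark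
Reagents that add atoms: N-iodosuccinimide, O=C1CCC(=O)N1I
Why: Electrophilic aromatic iodination meets two symmetry-equivalent free positions on the tetraalkoxy ring, the first iodine slows a second attack, and the benzyl rings are far less activated.

Step 10
Reactants: 13 (1R,2S)-2-phenylcyclohexan-1-ol, 14 trichloroethylene
Product: 16 (E)-1,2-dichlorovinyl (1R,2S)-2-phenylcyclohexyl ether, via dichloroacetylene 15 (not isolated)
Conditions: KH, THF, 0 °C → rt; then 14, −50 °C → rt
Reagents that add atoms: none
Why: In this elimination–addition the alkoxide dehydrochlorinates 14 and adds anti across 15 as it forms, and the auxiliary keeps its configuration because the carbinol C–O bond is never broken.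

Step 11
Reactants: 16 (E)-1,2-dichlorovinyl (1R,2S)-2-phenylcyclohexyl ether, 12 1,4-bis(benzyloxy)-5-iodo-2,3-dimethoxybenzene
Product: 20 1,4-bis(benzyloxy)-2,3-dimethoxy-5-({[(1R,2S)-2-phenylcyclohexyl]oxy}ethynyl)benzene, via chloroethynyl ether 17 (not isolated), via lithium acetylide 18 (not isolated), via chlorozinc acetylide 19 (not isolated)
Conditions: n-BuLi (2.1 equiv), THF, −78 → −40 °C; ZnCl2, −40 → 0 °C; 12, Pd(PPh3)4 (5 mol %), rt; Et3N-treated silica
Reagents that add atoms: none
Why: In this Negishi coupling n-BuLi removes HCl from 16 and exchanges the remaining chlorine of 17 for lithium, ZnCl2 converts 18 into the less basic 19, and zerovalent palladium inserts into the C–I bond of 12 and forms the sp–sp2 bond, a sequence established for alkoxyethynylzinc chlorides and aryl iodides.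

Step 12
Reactants: 20 1,4-bis(benzyloxy)-2,3-dimethoxy-5-({[(1R,2S)-2-phenylcyclohexyl]oxy}ethynyl)benzene
Product: 21 1,4-bis(benzyloxy)-2,3-dimethoxy-5-[(Z)-2-{[(1R,2S)-2-phenylcyclohexyl]oxy}ethenyl]benzene
Conditions: H2 (1 atm), Pd/CaCO3 poisoned with Pb(OAc)2, quinoline, EtOAc/hexane, rt
Reagents that add atoms: none
Why: Partial alkyne hydrogenation delivers one equivalent of hydrogen syn from the poisoned palladium surface and should stop at the (Z)-alkene, and this deactivated catalyst does not cleave benzyl ethers.

Step 13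
Reactants: 7 tert-butyl 2-(benzyloxy)-6-(hydroxymethyl)-3,4-dimethoxyphenyl carbonate, 21 1,4-bis(benzyloxy)-2,3-dimethoxy-5-[(Z)-2-{[(1R,2S)-2-phenylcyclohexyl]oxy}ethenyl]benzene
Product: 23 (2S,3S)-8-(benzyloxy)-3-[2,5-bis(benzyloxy)-3,4-dimethoxyphenyl]-6,7-dimethoxy-2-{[(1R,2S)-2-phenylcyclohexyl]oxy}chromane (2,3-cis), via ring A quinone methide 22 (not isolated)
Conditions: t-BuMgCl (1.05 equiv), 21 (2.5 equiv, excess recovered), Et2O, −78 °C → rt; aq. NH4Cl
Reagents that add atoms: none
Why: t-BuMgCl deprotonates the benzylic alcohol of 7, the Boc group shifts from the phenol oxygen to the alkoxide, and the magnesium phenoxide expels tert-butyl carbonate in a 1,4-elimination that releases 22 slowly and at low concentration. 22 then acts as an electron-poor 1-oxadiene (O1=C8a–C4a=C4) toward the electron-rich alkene of 21 in an inverse-electron-demand hetero-Diels–Alder reaction; the closest known reactions are the capture of O-Boc-derived ortho-quinone methides by enol ethers of trans-2-phenylcyclohexanol and, in racemic form, by beta-alkoxystyrenes to give 2-alkoxyisoflavans. The six-membered pyran ring closes in one concerted but asynchronous suprafacial [4+2] event in which C3–C4 bonding runs ahead of O1–C2 bonding and ring A regains aromaticity. Regioselectivity follows from polarity, since methylene C4 is the electrophilic end of the heterodiene and the aryl-bearing carbon is the nucleophilic end of the enol ether, so ring B ends up on C3. The 2,3-cis relation is carried over from the (Z)-alkene by suprafacial addition, and because C4 bears two hydrogens, endo and exo approach to one alkene face give the same product. The absolute configuration (2S,3S) comes from the auxiliary, whose phenyl group covers the re face of the alkoxy-bearing carbon in the s-trans enol ether so that 22 bonds to the open si face, while the excess of 21 keeps capture ahead of self-dimerisation of 22.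

Step 14
Reactants: 23 (2S,3S)-8-(benzyloxy)-3-[2,5-bis(benzyloxy)-3,4-dimethoxyphenyl]-6,7-dimethoxy-2-{[(1R,2S)-2-phenylcyclohexyl]oxy}chromane
Product: 24 (3S)-8-(benzyloxy)-3-[2,5-bis(benzyloxy)-3,4-dimethoxyphenyl]-6,7-dimethoxychromane
Conditions: Et3SiH (5 equiv), BF3·OEt2 (1.5 equiv), CH2Cl2, −78 → −40 °C; aq. NaHCO3
Reagents that add atoms: none
Why: In this ionic hydrogenation of an acetal BF3 ionises the more Lewis basic exocyclic alkoxy group and the silane delivers hydride to the cyclic oxocarbenium carbon C2, which erases the temporary centre, frees the auxiliary for reuse and leaves C3 (S) and the benzyl ethers untouched at low temperature.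

Step 15
Reactants: 24 (3S)-8-(benzyloxy)-3-[2,5-bis(benzyloxy)-3,4-dimethoxyphenyl]-6,7-dimethoxychromane
Product: 26 5-[(3S)-8-hydroxy-6,7-dimethoxy-3,4-dihydro-2H-chromen-3-yl]-2,3-dimethoxycyclohexa-2,5-diene-1,4-dione, via hydroquinone 25 (not isolated)
Conditions: H2 (1 atm), 10% Pd/C, EtOAc, rt; filter under Ar; then Ag2O (1.1 equiv), Na2SO4, 0 °C → rt
Reagents that add atoms: none
Why: Hydrogenolysis frees all three phenols and one equivalent of Ag2O should oxidise only the para-hydroquinone of ring B, because the ring A monophenol has no para oxygen partner and is harder to oxidise, and C3 takes no part in either event.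

Compound list
1 | 2-hydroxy-3,4-dimethoxybenzaldehyde | COc1ccc(C=O)c(O)c1OC | starting material
2 | 2-(benzyloxy)-3,4-dimethoxybenzaldehyde | COc1ccc(C=O)c(OCc2ccccc2)c1OC | intermediate
3 | 2-(benzyloxy)-3,4-dimethoxyphenyl formate | COc1ccc(OC=O)c(OCc2ccccc2)c1OC | intermediate
4 | 2-(benzyloxy)-3,4-dimethoxyphenol | COc1ccc(O)c(OCc2ccccc2)c1OC | intermediate
5 | 3-(benzyloxy)-2-hydroxy-4,5-dimethoxybenzaldehyde | COc1cc(C=O)c(O)c(OCc2ccccc2)c1OC | intermediate
6 | tert-butyl 2-(benzyloxy)-6-formyl-3,4-dimethoxyphenyl carbonate | COc1cc(C=O)c(OC(=O)OC(C)(C)C)c(OCc2ccccc2)c1OC | intermediate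
7 | tert-butyl 2-(benzyloxy)-6-(hydroxymethyl)-3,4-dimethoxyphenyl carbonate | COc1cc(CO)c(OC(=O)OC(C)(C)C)c(OCc2ccccc2)c1OC | intermediate
8 | 2,3-dimethoxyphenol | COc1cccc(O)c1OC | starting material
9 | 2,3-dimethoxy-1,4-benzoquinone | COC1=C(OC)C(=O)C=CC1=O | intermediate
10 | 2,3-dimethoxybenzene-1,4-diol | COc1c(O)ccc(O)c1OC | intermediate
11 | 1,4-bis(benzyloxy)-2,3-dimethoxybenzene | COc1c(OCc2ccccc2)ccc(OCc2ccccc2)c1OC | intermediate
12 | 1,4-bis(benzyloxy)-5-iodo-2,3-dimethoxybenzene | COc1c(OC)c(OCc2ccccc2)cc(I)c1OCc3ccccc3 | intermediate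
13 | (1R,2S)-2-phenylcyclohexan-1-ol (trans) | O[C@@H]1CCCC[C@H]1c1ccccc1 | starting material
14 | trichloroethylene | ClC=C(Cl)Cl | starting material
15 | dichloroacetylene | ClC#CCl | intermediate
16 | (E)-1,2-dichlorovinyl (1R,2S)-2-phenylcyclohexyl ether | Cl/C=C(/Cl)O[C@@H]1CCCC[C@H]1c1ccccc1 | intermediate
17 | chloroethynyl (1R,2S)-2-phenylcyclohexyl ether | ClC#CO[C@@H]1CCCC[C@H]1c1ccccc1 | intermediate
18 | lithium {[(1R,2S)-2-phenylcyclohexyl]oxy}acetylide | [Li]C#CO[C@@H]1CCCC[C@H]1c1ccccc1 | intermediate
19 | chloro({[(1R,2S)-2-phenylcyclohexyl]oxy}ethynyl)zinc | Cl[Zn]C#CO[C@@H]1CCCC[C@H]1c1ccccc1 | intermediate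
20 | 1,4-bis(benzyloxy)-2,3-dimethoxy-5-({[(1R,2S)-2-phenylcyclohexyl]oxy}ethynyl)benzene | COc1c(OC)c(OCc2ccccc2)cc(C#CO[C@@H]3CCCC[C@H]3c4ccccc4)c1OCc5ccccc5 | intermediate
21 | 1,4-bis(benzyloxy)-2,3-dimethoxy-5-[(Z)-2-{[(1R,2S)-2-phenylcyclohexyl]oxy}ethenyl]benzene | COc1c(OC)c(OCc2ccccc2)cc(/C=C\O[C@@H]3CCCC[C@H]3c4ccccc4)c1OCc5ccccc5 | intermediate
22 | 2-(benzyloxy)-3,4-dimethoxy-6-methylidenecyclohexa-2,4-dien-1-one (ring A ortho-quinone methide) | C=C1C=C(OC)C(OC)=C(OCc2ccccc2)C1=O | intermediate
23 | (2S,3S)-8-(benzyloxy)-3-[2,5-bis(benzyloxy)-3,4-dimethoxyphenyl]-6,7-dimethoxy-2-{[(1R,2S)-2-phenylcyclohexyl]oxy}chromane | COc1c(OC)c(OCc2ccccc2)cc([C@H]3[C@@H](O[C@@H]4CCCC[C@H]4c5ccccc5)Oc6c(cc(OC)c(OC)c6OCc7ccccc7)C3)c1OCc8ccccc8 | intermediate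
24 | (3S)-8-(benzyloxy)-3-[2,5-bis(benzyloxy)-3,4-dimethoxyphenyl]-6,7-dimethoxychromane | COc1c(OC)c(OCc2ccccc2)cc([C@H]3COc4c(cc(OC)c(OC)c4OCc5ccccc5)C3)c1OCc6ccccc6 | intermediate
25 | (3S)-3-(2,5-dihydroxy-3,4-dimethoxyphenyl)-6,7-dimethoxychroman-8-ol | COc1c(OC)c(O)cc([C@H]2COc3c(cc(OC)c(OC)c3O)C2)c1O | intermediate
26 | 5-[(3S)-8-hydroxy-6,7-dimethoxy-3,4-dihydro-2H-chromen-3-yl]-2,3-dimethoxycyclohexa-2,5-diene-1,4-dione | COC1=C(OC)C(=O)C([C@H]2COc3c(cc(OC)c(OC)c3O)C2)=CC1=O | target

Total step count: 15
Longest linear sequence: 9 steps, from 8 to 26 (steps 6, 7, 8, 9, 11, 12, 13, 14, 15)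

Steps most likely to fail

1. **Step 13.** The auxiliary may discriminate poorly between the two alkene faces, because its phenyl group lies nearer to C2 than to C3 and the twisted ring B can disturb the s-trans conformer. Capture of the quinone methide may also be slow. The fallback moves stereocontrol from the auxiliary to a catalyst.
   - It sets out from 23 of whatever diastereomeric purity. Catalytic p-TsOH in warm toluene eliminates the auxiliary alcohol and gives the achiral 8-(benzyloxy)-3-[2,5-bis(benzyloxy)-3,4-dimethoxyphenyl]-6,7-dimethoxy-4H-chromene F1.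
   - The trisubstituted enol ether double bond of this chromene is hydrogenated asymmetrically with a cationic iridium phosphine–oxazoline catalyst such as [Ir(cod)((S)-t-Bu-PHOX)][B(C6H3(CF3)2)4] under H2 pressure in CH2Cl2, with the ligand antipode fixed by a screen.
   - This reaction type is established for chromenes and isoflavenes and does not harm benzyl ethers. It returns to the route at 24.

2. **Step 14.** Ionisation may break the endocyclic O1–C2 bond, so that hydride capture opens the ring. Alternatively the oxocarbenium ion may lose the C3 proton, which would erode the configuration. The fallback replaces direct deoxygenation by opening and re-closing the ring.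
   - It sets out from 23. Brief hydrolysis with camphorsulfonic acid in aqueous MeCN gives (3S)-8-(benzyloxy)-3-[2,5-bis(benzyloxy)-3,4-dimethoxyphenyl]-6,7-dimethoxychroman-2-ol F2.
   - NaBH4 in cold MeOH reduces its open-chain form at once, before it can enolise, to (2S)-2-[2,5-bis(benzyloxy)-3,4-dimethoxyphenyl]-3-[3-(benzyloxy)-2-hydroxy-4,5-dimethoxyphenyl]propan-1-ol F3.
   - Mitsunobu etherification (PPh3, DIAD, THF) of the only free phenol with the primary alcohol re-forms O1–C2 and returns to the route at 24.

3. **Step 11.** The alkoxyacetylide may be protonated or hydrated. Oxidative addition to the hindered, electron-rich iodide may be slow. The aryl ynol ether may also lose the auxiliary by a thermal retro-ene process during a prolonged coupling. The fallback avoids ynol ethers and forms the vinyl C–O bond last.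
   - It sets out from 12. Iodine–magnesium exchange with i-PrMgCl·LiCl in THF at −20 °C and a DMF quench give 2,5-bis(benzyloxy)-3,4-dimethoxybenzaldehyde F4.
   - Stork–Zhao olefination with (iodomethyl)triphenylphosphonium iodide and NaN(SiMe3)2 at −78 °C gives 1,4-bis(benzyloxy)-5-[(Z)-2-iodoethenyl]-2,3-dimethoxybenzene F5.
   - Ullmann-type C–O coupling with alcohol 13 (CuI, 3,4,7,8-tetramethyl-1,10-phenanthroline, Cs2CO3, toluene, 80 °C) proceeds with retention of alkene geometry and returns to the route at 21.

Further compounds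
F1 | step 13 | 8-(benzyloxy)-3-[2,5-bis(benzyloxy)-3,4-dimethoxyphenyl]-6,7-dimethoxy-4H-chromene | COc1c(OC)c(OCc2ccccc2)cc(C3=COc4c(cc(OC)c(OC)c4OCc5ccccc5)C3)c1OCc6ccccc6
F2 | step 14 | (3S)-8-(benzyloxy)-3-[2,5-bis(benzyloxy)-3,4-dimethoxyphenyl]-6,7-dimethoxychroman-2-ol (anomer mixture at C2) | COc1c(OC)c(OCc2ccccc2)cc([C@H]3C(O)Oc4c(cc(OC)c(OC)c4OCc5ccccc5)C3)c1OCc6ccccc6
F3 | step 14 | (2S)-2-[2,5-bis(benzyloxy)-3,4-dimethoxyphenyl]-3-[3-(benzyloxy)-2-hydroxy-4,5-dimethoxyphenyl]propan-1-ol | COc1c(OC)c(OCc2ccccc2)cc([C@@H](CO)Cc3cc(OC)c(OC)c(OCc4ccccc4)c3O)c1OCc5ccccc5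
F4 | step 11 | 2,5-bis(benzyloxy)-3,4-dimethoxybenzaldehyde | COc1c(OC)c(OCc2ccccc2)cc(C=O)c1OCc3ccccc3
F5 | step 11 | 1,4-bis(benzyloxy)-5-[(Z)-2-iodoethenyl]-2,3-dimethoxybenzene | COc1c(OC)c(OCc2ccccc2)cc(/C=C\I)c1OCc3ccccc3
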